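**Retrosynthetic overview**
1. The butenolide is attached last: Heck coupling of the C9 vinyl group of 24 with 4-bromofuran-2(5H)-one 25.
2. C1–OH/C10–H come from an α-epoxide of C1=C10 (radical opening); the C6–C8 oxygens come from enone 15 by α-face epoxidation, reductive opening, enolate hydroxylation and hydroxyl-directed reduction.
3. Enone 15 comes from ketone 12 by dehydrogenation, methyl addition and oxidative 1,3-transposition.
4. Key step: ring B and the C9 quaternary centre are made together by a palladium hydride ring expansion (1,2-alkenyl shift) of the allenyl cyclopentenol 11 to cyclohexanone 12.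
5. Ring order: cyclopentenone 3 (C5 set by asymmetric conjugate addition) → ring A by aldol condensation (8) → ring B by ring expansion (12) → butenolide ring brought in intact.

Numbering: clerodane numbering is used for the bicyclic core (ring A = C1–C5, C10; ring B = C5–C10; C18 = CH2 on C4, C19 = methyl on C5, C17 = methyl on C8, C20 = methyl on C9, C11/C12 = vinyl carbons on C9). β is the face of the C19 and C20 methyl groups, α the opposite face.

Assumption: the enantiomer of the chiral carbene ligand (step 2) is taken to be the one that gives the drawn isomer; if induction is reversed, the mirror-image ligand is used. The enantiomer of the Trost ligand that gives the drawn isomer is used in step 5.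

Step 1
Reactants: 1 pent-4-ynal
Product: 2 5,5-dimethoxypent-1-yne
Conditions: HC(OMe)3, TsOH·H2O (cat.), MeOH, 23 °C
Reagents that add atoms: trimethyl orthoformate COC(OC)OC
Why: Acid-catalysed acetalisation masks the aldehyde so that it survives the aluminium hydride of step 2.

Step 2
Reactants: 2 5,5-dimethoxypent-1-yne; 3 3-methylcyclopent-2-en-1-one
Product: 5 (3R)-3-(5,5-dimethoxypent-1-en-2-yl)-3-methylcyclopentan-1-one, via alkenylalane 4 (not isolated)
Conditions: i-Bu2AlH, NiCl2(dppp) (3 mol %), THF, 4 °C; then 3, Cu(OTf)2 (5 mol %), chiral sulfonate-bearing imidazolinium salt (carbene precursor, 5 mol %), −30 → 4 °C; aq. HCl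
Reagents that add atoms: none
Why: Nickel-catalysed α-selective hydroalumination gives the 1,1-disubstituted alkenylalane, and its copper–carbene-catalysed asymmetric conjugate addition to the β-methyl enone forms the C5 quaternary centre (R) under ligand control while bringing in the exocyclic methylene.

Step 3
Reactants: 5 (3R)-3-(5,5-dimethoxypent-1-en-2-yl)-3-methylcyclopentan-1-one
Product: 8 (3aS)-3a-methyl-4-methylidene-2,3,3a,4,5,6-hexahydro-1H-inden-1-one, via keto aldehyde 6 (not isolated), via aldol adduct 7 (not isolated)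
Conditions: 1 M HCl, THF, 23 °C; then KOH, MeOH, 23 → 40 °C
Reagents that add atoms: none
Why: Acetal hydrolysis followed by intramolecular aldol condensation closes ring A, because only attack by C10 on the aldehyde gives a six-membered ring and dehydration then gives the C10=C1 enone, which cannot isomerise past quaternary C5.

Step 4
Reactants: 8 (3aS)-3a-methyl-4-methylidene-2,3,3a,4,5,6-hexahydro-1H-inden-1-one; 9 1-bromobut-2-yne
Product: 11 (1S,3aS)-1-(buta-2,3-dien-2-yl)-3a-methyl-4-methylidene-2,3,3a,4,5,6-hexahydro-1H-inden-1-ol, via organoindium 10 (not isolated)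
Conditions: In powder, THF/sat. aq. NH4Cl, 23 °C
Reagents that add atoms: none
Why: Barbier-type addition of the γ-substituted propargylindium reagent occurs with allylic transposition (SE2') to give the α-allenyl carbinol by 1,2-addition anti to the angular methyl, and the C8 carbinol centre is destroyed again in step 5.

Step 5
Reactants: 11 (1S,3aS)-1-(buta-2,3-dien-2-yl)-3a-methyl-4-methylidene-2,3,3a,4,5,6-hexahydro-1H-inden-1-ol
Product: 12 (1R,4aS)-1-ethenyl-1,4a-dimethyl-5-methylidene-3,4,4a,5,6,7-hexahydronaphthalen-2(1H)-one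
Conditions: Pd2(dba)3·CHCl3 (2.5 mol %), DACH-phenyl Trost ligand (7.5 mol %, the enantiomer that delivers (1R,4aS)-12), PhCO2H (10 mol %), Et3N (10 mol %), ClCH2CH2Cl, 60 °C
Reagents that add atoms: none
Why: Proposed new method: zerovalent palladium and benzoic acid give a palladium hydride that adds to the allene (hydrogen to the central carbon) to form a π-allyl complex, and the alkenyl ring carbon C10 then shifts from the carbinol carbon C8 to the substituted allyl terminus C9 anti to palladium while C8 becomes the ketone (semipinacol-type Wagner–Meerwein 1,2-shift), which enlarges the cyclopentenol to the six-membered ring B and creates the C9 quaternary centre (methyl β, vinyl α) through the ligand's control of the π-allyl face; the closest known reaction is the palladium-catalysed asymmetric ring expansion of allenylcyclobutanols to 2-vinylcyclopentanones, which has not been shown for unstrained five-membered carbinols or for migration of an sp2 ring carbon, the driving force here being ketone formation from an allene and the high migratory aptitude of the electron-rich alkenyl carbon.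

Step 6
Reactants: 12 (1R,4aS)-1-ethenyl-1,4a-dimethyl-5-methylidene-3,4,4a,5,6,7-hexahydronaphthalen-2(1H)-one
Product: 13 (1R,4aS)-1-ethenyl-1,4a-dimethyl-5-methylidene-4a,5,6,7-tetrahydronaphthalen-2(1H)-one
Conditions: IBX (2 equiv), 4-methoxypyridine N-oxide (2 equiv), DMSO, 23 → 40 °C
Reagents that add atoms: none
Why: IBX dehydrogenation of the ketone through its only enolisable position (C7, since C9 is quaternary) gives the C6=C7 enone without touching the isolated alkenes.

Step 7
Reactants: 13 (1R,4aS)-1-ethenyl-1,4a-dimethyl-5-methylidene-4a,5,6,7-tetrahydronaphthalen-2(1H)-one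
Product: 14 (1R,4aS)-1-ethenyl-1,2,4a-trimethyl-5-methylidene-1,2,4a,5,6,7-hexahydronaphthalen-2-ol (C2 epimers)
Conditions: MeLi (3 equiv), CeCl3, THF, −78 °C; aq. NH4Cl
Reagents that add atoms: methyllithium [Li]C
Why: Cerium-mediated 1,2-addition of methyl to the hindered enone carbonyl installs C17, and the configuration of the new carbinol is irrelevant because it is erased in step 8.

Step 8
Reactants: 14 (1R,4aS)-1-ethenyl-1,2,4a-trimethyl-5-methylidene-1,2,4a,5,6,7-hexahydronaphthalen-2-ol (C2 epimers)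
Product: 15 (4S,8aS)-4-ethenyl-3,4,8a-trimethyl-8-methylidene-6,7,8,8a-tetrahydronaphthalen-1(4H)-one
Conditions: (C5H5NH)[CrO3Cl] (3 equiv), 4 Å MS, CH2Cl2, 23 °C
Reagents that add atoms: pyridinium chlorochromate [O-][Cr](=O)(=O)Cl.c1cc[nH+]cc1
Why: Dauben–Babler oxidative 1,3-transposition, in which the tertiary allylic chromate ester rearranges to C6 and is oxidised there, moves the oxygen to C6 and leaves C8 as an sp2 carbon carrying the methyl, so that the C8 oxygen can later be delivered from the open α-face.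

Step 9
Reactants: 15 (4S,8aS)-4-ethenyl-3,4,8a-trimethyl-8-methylidene-6,7,8,8a-tetrahydronaphthalen-1(4H)-one
Product: 16 1α,10α-epoxy-9α-ethenyl-5β,8,9β-trimethyl-4-methylidenedecal-7-en-6-one
Conditions: mCPBA (1.05 equiv), NaHCO3, CH2Cl2, −20 °C
Reagents that add atoms: 3-chloroperbenzoic acid OOC(=O)c1cccc(Cl)c1
Why: Prilezhaev epoxidation selects the most electron-rich, trisubstituted C1=C10 alkene (expected to be roughly tenfold faster than the 1,1-disubstituted methylene and much faster than the vinyl group, the enone being inert) from the α-face opposite the C19 and C20 methyls, which sets the C1–O bond and makes C10 tetrahedral for the face-selective steps on ring B.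

Step 10
Reactants: 16 1α,10α-epoxy-9α-ethenyl-5β,8,9β-trimethyl-4-methylidenedecal-7-en-6-one
Product: 17 1α,10α:7α,8α-diepoxy-9α-ethenyl-5β,8β,9β-trimethyl-4-methylidenedecalin-6-one
Conditions: 30 % H2O2, NaOH (cat.), MeOH, 0 → 23 °C
Reagents that add atoms: hydrogen peroxide OO
Why: Weitz–Scheffer nucleophilic epoxidation touches only the enone, and because ring B is now a half-chair with the C9 β-methyl pseudoaxial the hydroperoxide adds to C8 from the α-face and sets the C8–O bond α.

Step 11
Reactants: 17 1α,10α:7α,8α-diepoxy-9α-ethenyl-5β,8β,9β-trimethyl-4-methylidenedecalin-6-one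
Product: 18 1α,10α-epoxy-9α-ethenyl-8α-hydroxy-5β,8β,9β-trimethyl-4-methylidenedecalin-6-one
Conditions: SmI2 (2.2 equiv), MeOH, THF, −90 °C
Reagents that add atoms: none
Why: Single-electron reduction of the α,β-epoxy ketone by divalent samarium cleaves only the C7–O bond next to the carbonyl, so the tertiary 8α-alcohol is kept with retention and the isolated epoxide and alkenes are untouched.

Step 12
Reactants: 18 1α,10α-epoxy-9α-ethenyl-8α-hydroxy-5β,8β,9β-trimethyl-4-methylidenedecalin-6-one
Product: 20 1α,10α-epoxy-9α-ethenyl-7α,8α-dihydroxy-5β,8β,9β-trimethyl-4-methylidenedecalin-6-one, via dilithium enolate 19 (not isolated)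
Conditions: LiN(i-Pr)2 (2.3 equiv), THF, −78 °C; then 2-(phenylsulfonyl)-3-phenyloxaziridine, −78 °C; aq. NH4Cl
Reagents that add atoms: 2-(phenylsulfonyl)-3-phenyloxaziridine O=S(=O)(c1ccccc1)N1OC1c1ccccc1
Why: Davis oxidation of the only possible enolate (C5 is quaternary) takes place at C7 from the α-face, because the β-face is blocked by the syn-axial C19 and C20 methyls, and gives the equatorial 7α-alcohol.

Step 13
Reactants: 20 1α,10α-epoxy-9α-ethenyl-7α,8α-dihydroxy-5β,8β,9β-trimethyl-4-methylidenedecalin-6-one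
Product: 21 1α,10α-epoxy-9α-ethenyl-8α-hydroxy-5β,8β,9β-trimethyl-4-methylidene-6-oxodecalin-7α-yl 2-methylpropanoate
Conditions: i-PrCOCl (1.5 equiv), Et3N, DMAP (cat.), CH2Cl2, 0 °C
Reagents that add atoms: 2-methylpropanoyl chloride CC(C)C(Cl)=O
Why: DMAP-catalysed acylation takes the only secondary hydroxyl, the tertiary C8 alcohol next to a quaternary carbon being unreactive.

Step 14
Reactants: 21 1α,10α-epoxy-9α-ethenyl-8α-hydroxy-5β,8β,9β-trimethyl-4-methylidene-6-oxodecalin-7α-yl 2-methylpropanoate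
Product: 22 1α,10α-epoxy-9α-ethenyl-6β,8α-dihydroxy-5β,8β,9β-trimethyl-4-methylidenedecalin-7α-yl 2-methylpropanoate
Conditions: Me4N[BH(OAc)3] (5 equiv), MeCN/AcOH (10:1), −30 °C
Reagents that add atoms: none
Why: Evans–Saksena hydroxyl-directed reduction, in which the axial 8α-OH binds the borohydride and delivers hydride to the α-face of C6 (also the face not shielded by the C19 methyl), gives the equatorial 6β-alcohol under acidic conditions that prevent acyl migration.

Step 15
Reactants: 22 1α,10α-epoxy-9α-ethenyl-6β,8α-dihydroxy-5β,8β,9β-trimethyl-4-methylidenedecalin-7α-yl 2-methylpropanoate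
Product: 23 6β-acetoxy-1α,10α-epoxy-9α-ethenyl-8α-hydroxy-5β,8β,9β-trimethyl-4-methylidenedecalin-7α-yl 2-methylpropanoate
Conditions: Ac2O, DMAP, pyridine, 40 °C
Reagents that add atoms: acetic anhydride CC(=O)OC(C)=O
Why: DMAP-catalysed acetylation of the secondary C6 alcohol, the tertiary C8 alcohol being inert under these conditions.

Step 16
Reactants: 23 6β-acetoxy-1α,10α-epoxy-9α-ethenyl-8α-hydroxy-5β,8β,9β-trimethyl-4-methylidenedecalin-7α-yl 2-methylpropanoate
Product: 24 6β-acetoxy-9α-ethenyl-1α,8α-dihydroxy-5β,8β,9β-trimethyl-4-methylidene-10α-H-decalin-7α-yl 2-methylpropanoate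
Conditions: Cp2TiCl2 (2.5 equiv), Zn dust, THF, 23 °C; then 23, t-BuSH (10 equiv), 23 °C; aq. HCl
Reagents that add atoms: none
Why: Nugent–RajanBabu reductive epoxide opening by trivalent titanium cleaves the C10–O bond to the tertiary C10 radical (C1–O retained, α), which takes a hydrogen atom from the thiol on the α-face opposite the two β-methyls to give the trans ring fusion, the fast thiol donor outrunning 3-exo cyclisation onto the neighbouring alkenes.

Step 17
Reactants: 24 6β-acetoxy-9α-ethenyl-1α,8α-dihydroxy-5β,8β,9β-trimethyl-4-methylidene-10α-H-decalin-7α-yl 2-methylpropanoate; 25 4-bromofuran-2(5H)-one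
Product: 26 CNP0215764.1
Conditions: Pd(OAc)2 (10 mol %), Bu4NCl, NaHCO3, DMF, 60 °C
Reagents that add atoms: none
Why: Mizoroki–Heck reaction under Jeffery conditions, with oxidative addition to the bromobutenolide, insertion at the terminal carbon of the monosubstituted vinyl group (the 1,1-disubstituted methylene is much slower) and syn β-hydride elimination, gives the (E)-diene and completes the target.

**Compound list**
1 | pent-4-ynal | C#CCCC=O | starting material
2 | 5,5-dimethoxypent-1-yne | C#CCCC(OC)OC | intermediate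
3 | 3-methylcyclopent-2-en-1-one | CC1=CC(=O)CC1 | starting material
4 | (5,5-dimethoxypent-1-en-2-yl)bis(2-methylpropyl)alumane (alkenylalane) | C=C(CCC(OC)OC)[Al](CC(C)C)CC(C)C | intermediate
5 | (3R)-3-(5,5-dimethoxypent-1-en-2-yl)-3-methylcyclopentan-1-one | C=C(CCC(OC)OC)[C@@]1(C)CC(=O)CC1 | intermediate
6 | 4-[(1R)-1-methyl-3-oxocyclopentyl]pent-4-enal (keto aldehyde) | O=CCCC(=C)[C@@]1(C)CC(=O)CC1 | intermediate
7 | (3aR)-7-hydroxy-3a-methyl-4-methylideneoctahydro-1H-inden-1-one (aldol adduct, C7/C7a unassigned) | C=C1CCC(O)C2[C@@]1(C)CCC2=O | intermediate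
8 | (3aS)-3a-methyl-4-methylidene-2,3,3a,4,5,6-hexahydro-1H-inden-1-one | C=C1CCC=C2[C@@]1(C)CCC2=O | intermediate
9 | 1-bromobut-2-yne | CC#CCBr | starting material
10 | but-2-yn-1-ylindium dibromide (organoindium, simplest formulation) | CC#CC[In](Br)Br | intermediate
11 | (1S,3aS)-1-(buta-2,3-dien-2-yl)-3a-methyl-4-methylidene-2,3,3a,4,5,6-hexahydro-1H-inden-1-ol | C=C1CCC=C2[C@@]1(C)CC[C@]2(O)C(C)=C=C | intermediate
12 | (1R,4aS)-1-ethenyl-1,4a-dimethyl-5-methylidene-3,4,4a,5,6,7-hexahydronaphthalen-2(1H)-one | C=C1CCC=C2[C@@]1(C)CCC(=O)[C@]2(C)C=C | intermediate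
13 | (1R,4aS)-1-ethenyl-1,4a-dimethyl-5-methylidene-4a,5,6,7-tetrahydronaphthalen-2(1H)-one | C=C1CCC=C2[C@@]1(C)C=CC(=O)[C@]2(C)C=C | intermediate
14 | (1R,4aS)-1-ethenyl-1,2,4a-trimethyl-5-methylidene-1,2,4a,5,6,7-hexahydronaphthalen-2-ol (C2 epimers) | C=C1CCC=C2[C@@]1(C)C=CC(C)(O)[C@]2(C)C=C | intermediate
15 | (4S,8aS)-4-ethenyl-3,4,8a-trimethyl-8-methylidene-6,7,8,8a-tetrahydronaphthalen-1(4H)-one | C=C1CCC=C2[C@@]1(C)C(=O)C=C(C)[C@]2(C)C=C | intermediate
16 | 1α,10α-epoxy-9α-ethenyl-5β,8,9β-trimethyl-4-methylidenedecal-7-en-6-one | C=C1CC[C@H]2O[C@@]23[C@@]1(C)C(=O)C=C(C)[C@]3(C)C=C | intermediate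
17 | 1α,10α:7α,8α-diepoxy-9α-ethenyl-5β,8β,9β-trimethyl-4-methylidenedecalin-6-one | C=C1CC[C@H]2O[C@@]23[C@@]1(C)C(=O)[C@@H]4O[C@]4(C)[C@]3(C)C=C | intermediate
18 | 1α,10α-epoxy-9α-ethenyl-8α-hydroxy-5β,8β,9β-trimethyl-4-methylidenedecalin-6-one | C=C1CC[C@H]2O[C@@]23[C@@]1(C)C(=O)C[C@](C)(O)[C@]3(C)C=C | intermediate
19 | dilithium C6-enolate C8-alkoxide of 18 | [Li+].[Li+].C=C1CC[C@H]2O[C@@]23[C@@]1(C)C([O-])=C[C@](C)([O-])[C@]3(C)C=C | intermediate
20 | 1α,10α-epoxy-9α-ethenyl-7α,8α-dihydroxy-5β,8β,9β-trimethyl-4-methylidenedecalin-6-one | C=C1CC[C@H]2O[C@@]23[C@@]1(C)C(=O)[C@H](O)[C@](C)(O)[C@]3(C)C=C | intermediate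
21 | 1α,10α-epoxy-9α-ethenyl-8α-hydroxy-5β,8β,9β-trimethyl-4-methylidene-6-oxodecalin-7α-yl 2-methylpropanoate | C=C1CC[C@H]2O[C@@]23[C@@]1(C)C(=O)[C@H](OC(=O)C(C)C)[C@](C)(O)[C@]3(C)C=C | intermediate
22 | 1α,10α-epoxy-9α-ethenyl-6β,8α-dihydroxy-5β,8β,9β-trimethyl-4-methylidenedecalin-7α-yl 2-methylpropanoate | C=C1CC[C@H]2O[C@@]23[C@@]1(C)[C@@H](O)[C@H](OC(=O)C(C)C)[C@](C)(O)[C@]3(C)C=C | intermediate
23 | 6β-acetoxy-1α,10α-epoxy-9α-ethenyl-8α-hydroxy-5β,8β,9β-trimethyl-4-methylidenedecalin-7α-yl 2-methylpropanoate | C=C1CC[C@H]2O[C@@]23[C@@]1(C)[C@@H](OC(C)=O)[C@H](OC(=O)C(C)C)[C@](C)(O)[C@]3(C)C=C | intermediate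
24 | 6β-acetoxy-9α-ethenyl-1α,8α-dihydroxy-5β,8β,9β-trimethyl-4-methylidene-10α-H-decalin-7α-yl 2-methylpropanoate (1R,5R,6R,7S,8R,9R,10S; trans-fused) | C=C1CC[C@@H](O)[C@H]2[C@@]1(C)[C@@H](OC(C)=O)[C@H](OC(=O)C(C)C)[C@](C)(O)[C@]2(C)C=C | intermediate
25 | 4-bromofuran-2(5H)-one | BrC1=CC(=O)OC1 | starting material
26 | CNP0215764.1, (1R,5R,6R,7S,8R,9R,10S)-6-acetoxy-1,8-dihydroxy-7-(2-methylpropanoyloxy)cleroda-4(18),11E,13-trien-15,16-olide | C=C1CC[C@@H](O)[C@H]2[C@@]1(C)[C@@H](OC(C)=O)[C@H](OC(=O)C(C)C)[C@](C)(O)[C@]2(C)/C=C/C1=CC(=O)OC1 | target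

**Totals**
Total step count: 17. Longest linear sequence: 17 steps (from pent-4-ynal 1 to 26).

**Steps most likely to fail**

Step 5 (new ring expansion; risk of no shift without ring strain, or of the wrong C9 epimer). The fallback sets out from 8 and returns at 12, using a selenium-induced semipinacol shift. Addition of (E)-but-2-en-2-yllithium (from (E)-2-bromobut-2-ene and t-BuLi, with CeCl3, THF, −78 °C) to 8 gives the alkenyl carbinol (1S,3aS)-1-[(2E)-but-2-en-2-yl]-3a-methyl-4-methylidene-2,3,3a,4,5,6-hexahydro-1H-inden-1-ol F1. PhSeCl (CH2Cl2, −78 °C) forms the seleniranium ion on the side-chain alkene and the ring alkenyl carbon C10 shifts to C9, giving the ring-enlarged selenide (1R,4aS)-1,4a-dimethyl-5-methylidene-1-[1-(phenylselanyl)ethyl]-3,4,4a,5,6,7-hexahydronaphthalen-2(1H)-one F2. H2O2/pyridine then oxidises selenium, and the selenoxide can only eliminate towards the methyl group, which gives the vinyl ketone 12 (C9 epimers separated at this point).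

Step 10 (the β-carbon C8 is flanked by a quaternary centre and may resist hydroperoxide). The fallback sets out from 16 and returns at 18, replacing steps 10 and 11 by boron chemistry. CuCl/NaOt-Bu/DPEphos-catalysed conjugate addition of B2pin2 (MeOH, THF, 23 °C) from the α-face gives the tertiary boronate 1α,10α-epoxy-9α-ethenyl-5β,8β,9β-trimethyl-4-methylidene-8α-(4,4,5,5-tetramethyl-1,3,2-dioxaborolan-2-yl)decalin-6-one F3. NaBO3·4H2O (THF/H2O) oxidises the C–B bond with retention to the 8α-hydroxy ketone 18.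

Step 12 (the dilithium species 19 may undergo retro-aldol cleavage). The fallback sets out from 18 and returns at 20, using soft enolisation and a Rubottom oxidation. TMSOTf/Et3N (CH2Cl2, 0 °C) gives the bis-silyl compound 1α,10α-epoxy-9α-ethenyl-5β,8β,9β-trimethyl-4-methylidene-6,8α-bis(trimethylsilyloxy)decal-6-ene F4. Dimethyldioxirane (acetone, −78 °C) oxidises only the electron-rich silyl enol ether, from the α-face, and silyl migration gives 1α,10α-epoxy-9α-ethenyl-5β,8β,9β-trimethyl-4-methylidene-7α,8α-bis(trimethylsilyloxy)decalin-6-one F5. Citric acid in MeOH removes both silyl groups to give 20.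

**Further compounds**
F1 | step 5 | (1S,3aS)-1-[(2E)-but-2-en-2-yl]-3a-methyl-4-methylidene-2,3,3a,4,5,6-hexahydro-1H-inden-1-ol | C=C1CCC=C2[C@@]1(C)CC[C@]2(O)/C(C)=C/C
F2 | step 5 | (1R,4aS)-1,4a-dimethyl-5-methylidene-1-[1-(phenylselanyl)ethyl]-3,4,4a,5,6,7-hexahydronaphthalen-2(1H)-one | C=C1CCC=C2[C@@]1(C)CCC(=O)[C@]2(C)C(C)[Se]c1ccccc1
F3 | step 10 | 1α,10α-epoxy-9α-ethenyl-5β,8β,9β-trimethyl-4-methylidene-8α-(4,4,5,5-tetramethyl-1,3,2-dioxaborolan-2-yl)decalin-6-one | C=C1CC[C@H]2O[C@@]23[C@@]1(C)C(=O)C[C@](C)(B4OC(C)(C)C(C)(C)O4)[C@]3(C)C=C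
F4 | step 12 | 1α,10α-epoxy-9α-ethenyl-5β,8β,9β-trimethyl-4-methylidene-6,8α-bis(trimethylsilyloxy)decal-6-ene | C=C1CC[C@H]2O[C@@]23[C@@]1(C)C(O[Si](C)(C)C)=C[C@](C)(O[Si](C)(C)C)[C@]3(C)C=C
F5 | step 12 | 1α,10α-epoxy-9α-ethenyl-5β,8β,9β-trimethyl-4-methylidene-7α,8α-bis(trimethylsilyloxy)decalin-6-one | C=C1CC[C@H]2O[C@@]23[C@@]1(C)C(=O)[C@H](O[Si](C)(C)C)[C@](C)(O[Si](C)(C)C)[C@]3(C)C=C
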